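(Readings and results come from a simulation with constants of no real substance; scatter was added.)

Of the solid electrophile charged, the readings count two amounts: electrophile in solution and target already formed. Their sum is what has left the solid.

| flask | solid electrophile | nucleophile | remark | time |
|---|---|---|---|---|
| east | 0.050 M | 0.55 equiv | run made earlier |  |
| west | 0.050 M | 2.2 equiv | run made earlier |  |
| north | 0.025 M | 1.1 equiv | run made earlier |  |
| flask | 0.050 M | 1.10 equiv |  | 6.0 h |

| run | time / h | target / % | electrophile / % |
|---|---|---|---|
| east | 0.667 | 0.4 | 5.2 |
| east | 1.33 | 0.6 | 9.7 |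
| east | 2.00 | 1.9 | 14.0 |
| east | 3.00 | 3.3 | 18.4 |
| east | 4.00 | 5.2 | 21.8 |
| east | 5.00 | 7.4 | 23.8 |
| west | 0.250 | 0.2 | 2.2 |
| west | 0.667 | 1.3 | 5.2 |
| west | 1.33 | 2.1 | 8.0 |
| west | 2.00 | 5.5 | 10.5 |
| west | 3.00 | 10.2 | 12.3 |
| west | 4.00 | 15.0 | 14.1 |
| west | 5.00 | 20.7 | 14.8 |
| north | 0.417 | 0 | 7.2 |
| north | 0.667 | 0.4 | 11.7 |
| north | 1.33 | 1.2 | 20.2 |
| north | 2.50 | 5.1 | 32.2 |
| north | 5.00 | 14.5 | 48.0 |

(scatter of a reading: 0.3 percentage points)

- solid electrophile is a solid; its amount is given per volume of the solution
- at the start none of the solid electrophile is in solution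
- electrophile means what is dissolved; the solid is not counted in it

1. target at 6.0 h, in percent of the solid electrophile charged
2. concentration of electrophile in solution at 6.0 h, in percent of saturation

North's sum, rescaled to the flask's charge, rises at 0.0907 h⁻¹ of the charge over its first readings; this reading is taken as the feed at the start. Between 3.00 h and 5.00 h, east's sum rises at 0.0475 h⁻¹, with electrophile at 21.8% midway. So the feed falls with dissolved electrophile, through a dissolving constant of 0.198 h⁻¹.

Over those hours, target forms at 0.372 h⁻¹ per unit of electrophile in west. East gives 0.0940 h⁻¹, a quarter of that, on a quarter of west's nucleophile. For the flask, with half of west's nucleophile, this reckoning therefore takes a pseudo-first-order constant of 0.186 h⁻¹.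

In this reckoning, dissolved electrophile in the flask gains the feed and loses in proportion to itself through both constants. Their sum is the clearing constant, 0.384 h⁻¹, the rate at which the solution climbs to its level, feed over clearing constant, here 23.6%. Integrated:

electrophile = level × (1 − exp(−clearing constant × time))

target = 0.186 h⁻¹ × level × (time − (1 − exp(−clearing constant × time)) / clearing constant)

At 6.0 h this reckoning gives electrophile 21.2% and target 16.1%. Saturation, reckoned as feed over dissolving constant, is 45.8%, so the reckoned electrophile stands at 46.4% of it.

The forecast, reading the target's rate as “first order in nucleophile and electrophile”, gives 16.4% and 46%, from constants read its own way.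

    electrophile + nucleophile → acid set free + target (k = 0.0687 L mol⁻¹ min⁻¹)
    nucleophile + acid set free ⇌ protonated nucleophile, settled at all times (K = 1000 L mol⁻¹)
    solid electrophile ⇌ electrophile, rate k3*(cs3 - [electrophile]) while solid is left; crystals form when [electrophile] > cs3 (solubility = 25.0 mM, k = 0.00297 min⁻¹)
    nucleophile → decomposition product (k = 1.14 × 10⁻⁶ min⁻¹)
    nucleophile + acid set free ⇌ idle adduct, settled at all times (K = 1780 L mol⁻¹)

The flask gives 16.3% of target, with electrophile at 43.8% of saturation. At 6.00 h it holds 70% of its nucleophile unbound. For a neighbouring flask with 0.20 M of solid electrophile, at the same equivalents and time, the reckoning divides the feed and multiplies the target constant by 4.00. Its clearing constant becomes 0.943 h⁻¹, its level 2.41% and its reckoned target 8.85%. That flask holds 2.31% of electrophile and 9.10% of target.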